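**Plan** (ring atoms numbered as in 7-oxabicyclo[4.1.0]hept-3-en-2-one: C-1 quaternary epoxide carbon, C-2 ketone, C-3 heptenyl carbon, C-4 CH2OH carbon, C-5 carbinol, C-6 epoxide CH, O-7 epoxide oxygen)

- Cuts, in retrosynthetic order: the ester O–Me bond and the C-3–heptenyl bond; a sacrificial carbinol carbon is put back on the C-4 CH2OH carbon; the O-7–C-6 bond is opened and O-7 re-bonded to C-4; then the ring bonds C-4–C-5 and C-6–C-1 are cut together.
- Enabling feature: O-7 on C-1, the C-2 ketone and the C-3=C-4 double bond make C-1/C-2/C-3/C-4 plus O-7 a masked 3-silyloxyfuran (O-7 is the furan oxygen). C-5/C-6 is then an (E)-2-bromovinylboron unit and the carbocycle is the six-membered ring of a 7-oxanorbornene.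
- Forward order of rings: furan-3(2H)-one from a hydroxy ynone; carbocycle plus a temporary 1,2-oxaborolane by a boron-tethered intramolecular furan Diels–Alder reaction; epoxide when fluoride makes the enolate expel O-7 from C-4 and the O-7 alkoxide displaces bromide at C-6; then glycol cleavage/reduction, Suzuki coupling and ester hydrolysis.
- Stereochemistry: a lipase-resolved (S)-carbinol on the tether fixes the furan face; the three-atom tether (exo boron) and the E alkene (endo bromine) fix C-5 and C-6 relative to O-7; the carbinol carbon is afterwards trimmed to the C-4 CH2OH.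

Key step: step 8

Remark: 7 is racemic and 8–11 are carried as two epimers at the carbon that becomes C-1; this centre is planar in furan 17, so the mixture is of no consequence.

**Step 1**
Reactants: 1 (tert-butyldiphenylsilyloxy)acetaldehyde; 2 ethynylmagnesium bromide
Product: 3 rac-1-[(tert-butyldiphenylsilyl)oxy]but-3-yn-2-ol
Conditions: THF, −78 → 0 °C; aq. NH4Cl
Reagents that add atoms: none
Why: Grignard 1,2-addition of the acetylide to the aldehyde should give the propargylic alcohol, the new carbinol centre being racemic at this stage.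

**Step 2**
Reactants: 3 rac-1-[(tert-butyldiphenylsilyl)oxy]but-3-yn-2-ol
Product: 4 (S)-1-[(tert-butyldiphenylsilyl)oxy]but-3-yn-2-ol
Conditions: Amano lipase PS, vinyl acetate, hexane, 30 °C, stopped near half conversion; chromatography
Reagents that add atoms: none
Why: Lipase-catalysed kinetic resolution by transesterification should acylate the (R)-alcohol (large CH2OSi arm, small ethynyl arm) and leave the (S)-alcohol, which is the source of absolute configuration for the whole route.

**Step 3**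
Reactants: 5 2-[(tert-butyldimethylsilyl)oxy]-N-methoxy-N-methylacetamide; 6 methyl (E)-4-bromo-2-methylbut-2-enoate
Product: 7 methyl (E)-5-[(tert-butyldimethylsilyl)oxy]-6-[methoxy(methyl)amino]-2-methyl-6-oxohex-2-enoate (racemic)
Conditions: LiN(iPr)2, THF, −78 °C; then 6, −78 → −20 °C
Reagents that add atoms: none
Why: SN2 alkylation of the α-silyloxy amide enolate by the primary allylic bromide should install the complete (E)-enoate side chain; the new centre is racemic and is erased later.

**Step 4**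
Reactants: 4 (S)-1-[(tert-butyldiphenylsilyl)oxy]but-3-yn-2-ol; 7 methyl (E)-5-[(tert-butyldimethylsilyl)oxy]-6-[methoxy(methyl)amino]-2-methyl-6-oxohex-2-enoate
Product: 8 methyl (2E,9S)-5-[(tert-butyldimethylsilyl)oxy]-10-[(tert-butyldiphenylsilyl)oxy]-9-hydroxy-2-methyl-6-oxodec-2-en-7-ynoate
Conditions: 4, n-BuLi (2 equiv), THF, −78 °C; then 7, −78 → −30 °C; aq. NH4Cl
Reagents that add atoms: none
Why: Weinreb ketone synthesis with the alkoxide–acetylide dianion should stop at the ynone through the chelated tetrahedral intermediate, the hindered conjugated methyl ester being left alone at low temperature.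

**Step 5**
Reactants: 8 methyl (2E,9S)-5-[(tert-butyldimethylsilyl)oxy]-10-[(tert-butyldiphenylsilyl)oxy]-9-hydroxy-2-methyl-6-oxodec-2-en-7-ynoate
Product: 9 methyl (2E,9S)-10-[(tert-butyldiphenylsilyl)oxy]-5,9-dihydroxy-2-methyl-6-oxodec-2-en-7-ynoate
Conditions: HF·pyridine, pyridine, THF, 0 °C → rt
Reagents that add atoms: none
Why: Acidic fluoride desilylation should remove the secondary α-keto TBS ether while the far more robust primary TBDPS ether stays.

**Step 6**
Reactants: 9 methyl (2E,9S)-10-[(tert-butyldiphenylsilyl)oxy]-5,9-dihydroxy-2-methyl-6-oxodec-2-en-7-ynoate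
Product: 11 methyl (E)-4-{5-[(1R)-2-[(tert-butyldiphenylsilyl)oxy]-1-hydroxyethyl]-4-iodo-3-oxo-2,3-dihydrofuran-2-yl}-2-methylbut-2-enoate, via furanone 10 (not isolated)
Conditions: Et2NH (cat.), EtOH, rt; evaporate; N-iodosuccinimide, MeCN, 0 °C → rt
Reagents that add atoms: N-iodosuccinimide (O=C1CCC(=O)N1I)
Why: Amine-catalysed oxa-Michael addition–cyclisation (5-endo-dig) of the α'-hydroxy ynone should give the furan-3(2H)-one, whose nucleophilic C-4 (α-carbon of the vinylogous ester) is then iodinated electrophilically.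

**Step 7**
Reactants: 12 acetylene; 13 boron tribromide
Product: 15 diisopropyl (E)-(2-bromovinyl)boronate, via dibromoborane 14 (not isolated)
Conditions: CH2Cl2, −78 °C; then iPr2O, −78 °C → rt; distillation
Reagents that add atoms: diisopropyl ether (CC(C)OC(C)C)
Why: Bromoboration of acetylene should deliver the (E)-2-bromovinylborane, and B–Br/ether exchange with diisopropyl ether converts it into the exchangeable diisopropyl ester without free HBr.

**Step 8**
Reactants: 11 methyl (E)-4-{5-[(1R)-2-[(tert-butyldiphenylsilyl)oxy]-1-hydroxyethyl]-4-iodo-3-oxo-2,3-dihydrofuran-2-yl}-2-methylbut-2-enoate; 15 diisopropyl (E)-(2-bromovinyl)boronate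
Product: 19 methyl (E)-4-{6-endo-bromo-4-[(1R)-2-[(tert-butyldiphenylsilyl)oxy]-1-hydroxyethyl]-5-exo-hydroxy-3-iodo-2-[(triisopropylsilyl)oxy]-7-oxabicyclo[2.2.1]hept-2-en-1-yl}-2-methylbut-2-enoate, via mixed boronate 16 (not isolated), via silyloxyfuran 17 (not isolated), via cycloadduct 18 (not isolated)
Conditions: 15, toluene, 4 Å sieves, 40 °C, reduced pressure; iPr2NEt, TIPSOTf, −78 → 0 °C; 70 °C; cool; Me3NO, THF, rt; aq. NaHCO3
Reagents that add atoms: triisopropylsilyl triflate (CC(C)[Si](C(C)C)(C(C)C)OS(=O)(=O)C(F)(F)F); trimethylamine N-oxide (C[N+](C)(C)[O-])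
Why: Transesterification hangs the (E)-2-bromovinylboron unit on the carbinol oxygen, soft enolisation with TIPSOTf aromatises the furanone to the electron-rich 3-silyloxyfuran 17, and a thermal, asynchronous but suprafacial [4+2] cycloaddition joins the furan α-carbon next to the silyloxy group (future C-1) to the bromine-bearing carbon (future C-6) and the other α-carbon (future C-4) to the boron-bearing carbon (future C-5), after which Me3NO oxidises the C–B bond with retention. The closest known reaction types are the alkenylboronate-tethered intramolecular Diels–Alder reaction of dienyl alcohols and the intramolecular Diels–Alder reaction of furans carrying a three-atom tether at the furfuryl carbon. The six-membered carbocycle closes by the [4+2] addition across the furan 2,5-positions (giving the 7-oxabicyclo[2.2.1]heptene), and the five-membered 1,2-oxaborolane closes in the same event in the fused mode, in which the tethered atom on the dienophile can only be exo. The two bridgehead centres follow from suprafacial addition to the furan, the exo C–B bond (hence the exo C-5 hydroxyl, cis to the bridging oxygen) from the three-atom tether, the endo C–Br bond from the E geometry of the alkene, and the absolute sense from the carbinol centre of 4, whose CH2OTBDPS arm should lie on the ring-oxygen side of the furan, away from the iodine, so that the tether reaches only one furan face. The step needs the furan to react in preference to the side-chain enoate and the right regiochemistry, both secured by the short tether and by the match between the nucleophilic furan carbon and the carbon β to boron, and it needs the adduct to escape cycloreversion, which cooling and immediate C–B oxidation should secure.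

**Step 9**
Reactants: 19 methyl (E)-4-{6-endo-bromo-4-[(1R)-2-[(tert-butyldiphenylsilyl)oxy]-1-hydroxyethyl]-5-exo-hydroxy-3-iodo-2-[(triisopropylsilyl)oxy]-7-oxabicyclo[2.2.1]hept-2-en-1-yl}-2-methylbut-2-enoate
Product: 23 methyl (E)-4-{(1R,5R,6R)-4-[(1S)-1,2-dihydroxyethyl]-5-hydroxy-3-iodo-2-oxo-7-oxabicyclo[4.1.0]hept-3-en-1-yl}-2-methylbut-2-enoate, via enolate 20 (not isolated), via ring-opened alkoxide 21 (not isolated), via silyl ether 22 (not isolated)
Conditions: TBAF (1 equiv), THF, −78 → 0 °C; then AcOH, TBAF, rt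
Reagents that add atoms: none
Why: Fluoride cleaves the enol silyl ether to enolate 20, which expels the bridging oxygen from C-4 (E1cB, retro-oxa-Michael) to give the enone and the tertiary C-1 alkoxide 21; this displaces the endo bromide at C-6 with inversion (Williamson-type 3-exo-tet epoxide closure), so the former furan oxygen becomes the epoxide oxygen cis to the C-5 hydroxyl, and buffered fluoride then removes the TBDPS group.

**Step 10**
Reactants: 23 methyl (E)-4-{(1R,5R,6R)-4-[(1S)-1,2-dihydroxyethyl]-5-hydroxy-3-iodo-2-oxo-7-oxabicyclo[4.1.0]hept-3-en-1-yl}-2-methylbut-2-enoate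
Product: 25 methyl (E)-4-[(1R,5R,6R)-5-hydroxy-4-(hydroxymethyl)-3-iodo-2-oxo-7-oxabicyclo[4.1.0]hept-3-en-1-yl]-2-methylbut-2-enoate, via aldehyde 24 (not isolated)
Conditions: NaIO4 on silica gel, CH2Cl2, 0 °C; filter; NaBH(OAc)3, AcOH, 0 °C
Reagents that add atoms: none
Why: Malaprade glycol cleavage removes the sacrificial carbon together with its stereocentre, and NaBH(OAc)3 should reduce the resulting aldehyde chemoselectively in the presence of the enone ketone and the ester.

**Step 11**
Reactants: 25 methyl (E)-4-[(1R,5R,6R)-5-hydroxy-4-(hydroxymethyl)-3-iodo-2-oxo-7-oxabicyclo[4.1.0]hept-3-en-1-yl]-2-methylbut-2-enoate; 26 (E)-hept-1-en-1-ylboronic acid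
Product: 27 methyl (E)-4-[(1R,5R,6R)-3-[(E)-hept-1-en-1-yl]-5-hydroxy-4-(hydroxymethyl)-2-oxo-7-oxabicyclo[4.1.0]hept-3-en-1-yl]-2-methylbut-2-enoate
Conditions: PdCl2(PhCN)2 (cat.), AsPh3, Ag2O, THF/H2O, rt
Reagents that add atoms: none
Why: Suzuki–Miyaura coupling of the α-iodoenone with the alkenylboronic acid should proceed at room temperature with retention of the E geometry, Ag2O serving as a mild base that spares the epoxy ketone.

**Step 12**
Reactants: 27 methyl (E)-4-[(1R,5R,6R)-3-[(E)-hept-1-en-1-yl]-5-hydroxy-4-(hydroxymethyl)-2-oxo-7-oxabicyclo[4.1.0]hept-3-en-1-yl]-2-methylbut-2-enoate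
Product: 28 ambuic acid (target)
Conditions: Me3SnOH, 1,2-dichloroethane, 60 °C; aq. KHSO4
Reagents that add atoms: trimethyltin hydroxide (C[Sn](C)(C)O)
Why: Trimethyltin hydroxide-mediated ester hydrolysis is near neutral and should free the acid without opening the epoxide or touching the enone.

**Compound list**

1 | (tert-butyldiphenylsilyloxy)acetaldehyde | O=CCO[Si](c1ccccc1)(c1ccccc1)C(C)(C)C | starting material
2 | ethynylmagnesium bromide | C#C[Mg]Br | starting material
3 | rac-1-[(tert-butyldiphenylsilyl)oxy]but-3-yn-2-ol | C#CC(O)CO[Si](c1ccccc1)(c1ccccc1)C(C)(C)C | intermediate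
4 | (S)-1-[(tert-butyldiphenylsilyl)oxy]but-3-yn-2-ol | C#C[C@H](O)CO[Si](c1ccccc1)(c1ccccc1)C(C)(C)C | intermediate
5 | 2-[(tert-butyldimethylsilyl)oxy]-N-methoxy-N-methylacetamide | CON(C)C(=O)CO[Si](C)(C)C(C)(C)C | starting material
6 | methyl (E)-4-bromo-2-methylbut-2-enoate | COC(=O)/C(C)=C/CBr | starting material
7 | methyl (E)-5-[(tert-butyldimethylsilyl)oxy]-6-[methoxy(methyl)amino]-2-methyl-6-oxohex-2-enoate, racemic | COC(=O)/C(C)=C/CC(O[Si](C)(C)C(C)(C)C)C(=O)N(C)OC | intermediate
8 | methyl (2E,9S)-5-[(tert-butyldimethylsilyl)oxy]-10-[(tert-butyldiphenylsilyl)oxy]-9-hydroxy-2-methyl-6-oxodec-2-en-7-ynoate, both C-5 epimers | COC(=O)/C(C)=C/CC(O[Si](C)(C)C(C)(C)C)C(=O)C#C[C@H](O)CO[Si](c1ccccc1)(c1ccccc1)C(C)(C)C | intermediate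
9 | methyl (2E,9S)-10-[(tert-butyldiphenylsilyl)oxy]-5,9-dihydroxy-2-methyl-6-oxodec-2-en-7-ynoate, both C-5 epimers | COC(=O)/C(C)=C/CC(O)C(=O)C#C[C@H](O)CO[Si](c1ccccc1)(c1ccccc1)C(C)(C)C | intermediate
10 | methyl (E)-4-{5-[(1R)-2-[(tert-butyldiphenylsilyl)oxy]-1-hydroxyethyl]-3-oxo-2,3-dihydrofuran-2-yl}-2-methylbut-2-enoate, both C-2 epimers | O=C1C=C([C@H](O)CO[Si](c2ccccc2)(c2ccccc2)C(C)(C)C)OC1C/C=C(\C)C(=O)OC | intermediate
11 | the 4-iodo derivative of 10 (4-iodofuran-3(2H)-one), both C-2 epimers | O=C1C(I)=C([C@H](O)CO[Si](c2ccccc2)(c2ccccc2)C(C)(C)C)OC1C/C=C(\C)C(=O)OC | intermediate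
12 | acetylene | C#C | starting material
13 | boron tribromide | BrB(Br)Br | starting material
14 | (E)-(2-bromovinyl)dibromoborane | Br/C=C/B(Br)Br | intermediate
15 | diisopropyl (E)-(2-bromovinyl)boronate | Br/C=C/B(OC(C)C)OC(C)C | intermediate
16 | mixed boronate: 11 with its carbinol oxygen bound to the (E)-(2-bromovinyl)(isopropoxy)boryl group | O=C1C(I)=C([C@@H](CO[Si](c2ccccc2)(c2ccccc2)C(C)(C)C)OB(OC(C)C)/C=C/Br)OC1C/C=C(\C)C(=O)OC | intermediate
17 | 2,3,4,5-tetrasubstituted furan: 2-[(E)-4-methoxy-3-methyl-4-oxobut-2-enyl], 3-(triisopropylsilyloxy), 4-iodo, 5-[(1R)-1-boryloxy-2-(TBDPS-oxy)ethyl] | CC(C)[Si](C(C)C)(C(C)C)Oc1c(I)c([C@@H](CO[Si](c2ccccc2)(c2ccccc2)C(C)(C)C)OB(OC(C)C)/C=C/Br)oc1C/C=C(\C)C(=O)OC | intermediate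
18 | cycloadduct: 7-oxabicyclo[2.2.1]hept-2-ene fused at C-4/C-5 to a 1,2-oxaborolane (B-isopropoxy), 6-endo-bromo, 3-iodo, 2-silyloxy | IC1=C(O[Si](C(C)C)(C(C)C)C(C)C)[C@]2(C/C=C(\C)C(=O)OC)O[C@]13[C@@H](CO[Si](c4ccccc4)(c4ccccc4)C(C)(C)C)OB(OC(C)C)[C@H]3[C@@H]2Br | intermediate
19 | methyl (E)-4-{6-endo-bromo-4-[(1R)-2-(TBDPS-oxy)-1-hydroxyethyl]-5-exo-hydroxy-3-iodo-2-(triisopropylsilyloxy)-7-oxabicyclo[2.2.1]hept-2-en-1-yl}-2-methylbut-2-enoate | IC1=C(O[Si](C(C)C)(C(C)C)C(C)C)[C@]2(C/C=C(\C)C(=O)OC)O[C@@]1([C@H](O)CO[Si](c1ccccc1)(c1ccccc1)C(C)(C)C)[C@@H](O)[C@@H]2Br | intermediate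
20 | tetrabutylammonium enolate formed from 19 by loss of the TIPS group | IC1=C([O-])[C@]2(C/C=C(\C)C(=O)OC)O[C@@]1([C@H](O)CO[Si](c1ccccc1)(c1ccccc1)C(C)(C)C)[C@@H](O)[C@@H]2Br.CCCC[N+](CCCC)(CCCC)CCCC | intermediate
21 | ring-opened tetrabutylammonium alkoxide: 5-bromo-4-hydroxy-2-iodo-6-oxido-cyclohex-2-enone, bromine trans to both oxygens | IC1=C([C@H](O)CO[Si](c2ccccc2)(c2ccccc2)C(C)(C)C)[C@@H](O)[C@H](Br)[C@]([O-])(C/C=C(\C)C(=O)OC)C1=O.CCCC[N+](CCCC)(CCCC)CCCC | intermediate
22 | TBDPS ether of 23 at the primary hydroxyl | IC1=C([C@H](O)CO[Si](c2ccccc2)(c2ccccc2)C(C)(C)C)[C@@H](O)[C@H]3O[C@@]3(C/C=C(\C)C(=O)OC)C1=O | intermediate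
23 | methyl (E)-4-{(1R,5R,6R)-4-[(1S)-1,2-dihydroxyethyl]-5-hydroxy-3-iodo-2-oxo-7-oxabicyclo[4.1.0]hept-3-en-1-yl}-2-methylbut-2-enoate | IC1=C([C@H](O)CO)[C@@H](O)[C@H]2O[C@@]2(C/C=C(\C)C(=O)OC)C1=O | intermediate
24 | methyl (E)-4-[(1R,5R,6R)-4-formyl-5-hydroxy-3-iodo-2-oxo-7-oxabicyclo[4.1.0]hept-3-en-1-yl]-2-methylbut-2-enoate | IC1=C(C=O)[C@@H](O)[C@H]2O[C@@]2(C/C=C(\C)C(=O)OC)C1=O | intermediate
25 | methyl (E)-4-[(1R,5R,6R)-5-hydroxy-4-(hydroxymethyl)-3-iodo-2-oxo-7-oxabicyclo[4.1.0]hept-3-en-1-yl]-2-methylbut-2-enoate | IC1=C(CO)[C@@H](O)[C@H]2O[C@@]2(C/C=C(\C)C(=O)OC)C1=O | intermediate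
26 | (E)-hept-1-en-1-ylboronic acid | CCCCC/C=C/B(O)O | starting material
27 | methyl ester of ambuic acid | CCCCC/C=C/C1=C(CO)[C@@H](O)[C@H]2O[C@@]2(C/C=C(\C)C(=O)OC)C1=O | intermediate
28 | ambuic acid, (E)-4-[(1R,5R,6R)-3-[(E)-hept-1-en-1-yl]-5-hydroxy-4-(hydroxymethyl)-2-oxo-7-oxabicyclo[4.1.0]hept-3-en-1-yl]-2-methylbut-2-enoic acid | CCCCC/C=C/C1=C(CO)[C@@H](O)[C@H]2O[C@@]2(C/C=C(\C)C(=O)O)C1=O | target

**Totals and risks**

Total step count: 12. Longest linear sequence: 10 steps (1, 2, 4, 5, 6, 8, 9, 10, 11, 12).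

Step 8. This pairing of a furan diene with a tethered bromoalkenylboronate is untested. The cycloaddition may stall or revert because the alkenylboronate is only weakly activated, the mixed boronate may scramble its ligands or hydrolyse before it cyclises, and facial control by the carbinol centre may be incomplete. The fallback sets out from 11 and 15 and comes back at 23. Both the enol and the carbinol of 11 are silylated with TIPSOTf/Et3N to give the bis(triisopropylsilyl) furan F1, and 15 is exchanged with pinacol to give pinacol (E)-(2-bromovinyl)boronate F2. The two are combined without a tether under high pressure (about 12 kbar, CH2Cl2, rt). The exo-boryl, endo-bromo cycloadduct F3 of the required facial series would have to be separated from its isomers, which are diastereomers because of the silylated carbinol centre. Oxidation with NaBO3·4H2O gives the hydroxy bromide F4, and TBAF under the conditions of step 9 (excess reagent, buffered in the second stage) gives 23.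

Step 9. Ring closure may be misdirected under basic fluoride: the C-5 or side-chain alkoxide may attack the carbon bearing bromine, or HBr may be lost with aromatisation. The fallback sets out from 19 and comes back at 23. Both free hydroxyls are masked with TESOTf/2,6-lutidine to give the bis(triethylsilyl) ether F5. TBAF (1 equiv, −78 °C) then triggers the same enolate, bridge-opening and epoxide-closure sequence with only the C-1 oxygen free, giving the silylated epoxy enone F6. Buffered TBAF at rt removes the three silyl ethers to give 23.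

Step 10. The aldehyde is part of a doubly activated iodo-enal next to an epoxy ketone, so over-reduction, conjugate reduction or hydrate formation may intervene. The fallback sets out from 19 and comes back at 25; it takes off the sacrificial carbon before the bridge is opened. HF·pyridine (MeCN, rt) hydrolyses the enol silyl ether without base and removes the TBDPS group, giving the bicyclic α-iodo ketone triol F7. NaIO4 cleaves its glycol to the bridgehead aldehyde F8, which has no conjugated carbonyl group, and NaBH(OAc)3 reduces it to the hydroxymethyl bromo ketone F9. DBU (1 equiv, CH2Cl2, 0 °C) then effects the E1cB opening of the bridge and the epoxide closure to give 25.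

Further compounds

F1 | step 8 | methyl (E)-4-{4-iodo-3-(triisopropylsilyloxy)-5-[(1R)-2-(TBDPS-oxy)-1-(triisopropylsilyloxy)ethyl]furan-2-yl}-2-methylbut-2-enoate | CC(C)[Si](C(C)C)(C(C)C)Oc1c(I)c([C@H](O[Si](C(C)C)(C(C)C)C(C)C)CO[Si](c2ccccc2)(c2ccccc2)C(C)(C)C)oc1C/C=C(\C)C(=O)OC
F2 | step 8 | pinacol (E)-(2-bromovinyl)boronate | Br/C=C/B1OC(C)(C)C(C)(C)O1
F3 | step 8 | untethered cycloadduct: 6-endo-bromo-5-exo-(pinacolboryl)-3-iodo-2-(triisopropylsilyloxy)-7-oxabicyclo[2.2.1]hept-2-ene with the C-1 enoate side chain and the C-4 bis-silylated glycol arm | IC1=C(O[Si](C(C)C)(C(C)C)C(C)C)[C@]2(C/C=C(\C)C(=O)OC)O[C@@]1([C@H](O[Si](C(C)C)(C(C)C)C(C)C)CO[Si](c1ccccc1)(c1ccccc1)C(C)(C)C)[C@@H](B1OC(C)(C)C(C)(C)O1)[C@@H]2Br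
F4 | step 8 | 5-exo-hydroxy analogue of F3 | IC1=C(O[Si](C(C)C)(C(C)C)C(C)C)[C@]2(C/C=C(\C)C(=O)OC)O[C@@]1([C@H](O[Si](C(C)C)(C(C)C)C(C)C)CO[Si](c1ccccc1)(c1ccccc1)C(C)(C)C)[C@@H](O)[C@@H]2Br
F5 | step 9 | bis(triethylsilyl) ether of 19 | IC1=C(O[Si](C(C)C)(C(C)C)C(C)C)[C@]2(C/C=C(\C)C(=O)OC)O[C@@]1([C@H](O[Si](CC)(CC)CC)CO[Si](c1ccccc1)(c1ccccc1)C(C)(C)C)[C@@H](O[Si](CC)(CC)CC)[C@@H]2Br
F6 | step 9 | bis(triethylsilyl) ether of 22 | IC1=C([C@H](O[Si](CC)(CC)CC)CO[Si](c2ccccc2)(c2ccccc2)C(C)(C)C)[C@@H](O[Si](CC)(CC)CC)[C@H]3O[C@@]3(C/C=C(\C)C(=O)OC)C1=O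
F7 | step 10 | methyl (E)-4-{6-endo-bromo-4-[(1R)-1,2-dihydroxyethyl]-5-exo-hydroxy-3-iodo-2-oxo-7-oxabicyclo[2.2.1]heptan-1-yl}-2-methylbut-2-enoate, either C-3 epimer | IC1C(=O)[C@]2(C/C=C(\C)C(=O)OC)O[C@@]1([C@H](O)CO)[C@@H](O)[C@@H]2Br
F8 | step 10 | 4-formyl analogue of F7 | IC1C(=O)[C@]2(C/C=C(\C)C(=O)OC)O[C@@]1(C=O)[C@@H](O)[C@@H]2Br
F9 | step 10 | 4-(hydroxymethyl) analogue of F7 | IC1C(=O)[C@]2(C/C=C(\C)C(=O)OC)O[C@@]1(CO)[C@@H](O)[C@@H]2Br
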